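Readings and results are simulated with made-up constants, and the scatter is random.

Set the even share as the zero of your scale: find the [second end groups] at which a first end group is as likely to become a link as a ring, and read every run against it.

| flask | first end groups | second end groups | remark | time |
|---|---|---|---|---|
| cedar | 0.031 M | 0.055 M | run made earlier |  |
| maple | 0.062 M | 0.055 M | run made earlier |  |
| ash | 0.050 M | 0.066 M | run made earlier |  |
| violet | 0.025 M | 0.0400 M |  | 25 h |
| red | 0.050 M | 0.0550 M |  | 25 h |

| run | time / h | links / % |
|---|---|---|
| cedar | 1.33 | 60.9 |
| cedar | 2.00 | 61.1 |
| cedar | 3.00 | 60.0 |
| cedar | 5.00 | 60.3 |
| cedar | 8.00 | 57.5 |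
| cedar | 12.0 | 55.5 |
| cedar | 20.0 | 54.1 |
| maple | 1.00 | 43.7 |
| maple | 2.50 | 41.5 |
| maple | 5.00 | 40.4 |
| maple | 8.00 | 40.9 |
| maple | 10.0 | 40.0 |
| maple | 15.0 | 39.1 |
| maple | 20.0 | 37.0 |
| ash | 1.33 | 59.5 |
| ash | 2.50 | 60.7 |
| ash | 5.00 | 58.3 |
| ash | 10.0 | 57.4 |
| ash | 20.0 | 53.5 |

(scatter of a reading: 0.5 percentage points)

1. the flask that ends with the higher amount of links, in percent of the first end groups charged, or "neither" when 2 percentage points or less lies between them (violet / red / neither)
2. final links, as a percentage of the first end groups charged, in violet
3. final links, as a percentage of the first end groups charged, in red

- candidate steps: first end groups + second end groups -> links; links -> over-reaction product; first end groups + second end groups -> rings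

Take the slow loss first. Between first and last readings the three runs together lose links at 0.00694 h⁻¹, so cedar's first reading goes back to 61.5% at zero time. Each of the two forming steps, to links and to rings, takes one second end group per first end group, so cedar's mean [second end groups] is 0.0395 M.

As a working rule, let links per ring equal [second end groups] divided by the even level 0.0248 M, the concentration giving equal shares; that ratio is a selectivity factor. First end groups are the limiting reagent in violet and red, with charges less than those of second end groups. At mean levels of 0.0275 M and 0.0300 M, and with 84.1% of the links surviving, I get 44.2% for violet and 46.0% for red.

The mean is the weak link, since red's [second end groups] falls from 0.0550 M to 0.00500 M, across the even level. So sum the share over the fall: links formed equal the first end groups charged, less the even level times the ln of (starting [second end groups] + even level) over (final [second end groups] + even level). Violet becomes 43.4% and red 43.0%, a gap of 0.40 percentage points, less than the margin. I commit to neither. Maple's first and last readings entered the loss rate, but the even level was taken from cedar. Maple has less second than first end groups; summing down to zero gives 41.3% at 2.50 h, against a reading of 41.5%.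

The forecast says violet, with 52.3% for violet and 45.3% for red, holding that “selectivity does not depend on concentration while first end groups are limiting”. There it parts from the even level.

The flask gives neither: violet 44.2%, red 43.7%.

    first end groups + second end groups → links (k = 68.8 M⁻¹ h⁻¹)
    links → over-reaction product (k = 0.00706 h⁻¹)
    first end groups + second end groups → rings, rate k3*[first end groups] as long as [second end groups] is above zero (k = 1.64 h⁻¹)

At 25 h, rings hold 47.4% of the first end groups charged in violet and 47.9% in red. Now raise red's second end groups to 0.093 M: the even level gives 61.1% links, and that neighbour flask gives 61.6%.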